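Ring A (C-1 to C-5 and C-10, eudesmane numbering) is disconnected as a [3+3] union: C-1–C-2–C-3 comes from allylidenetriphenylphosphorane, C-10–C-5–C-4 from a ring-B alkylidene β-diketone made from (−)-menthone. The key step forms C-1–C-10 (Michael addition creating the quaternary centre) and C-3=C-4 (intramolecular Wittig) in one operation and closes ring A as a diene. It exploits the 1,3-dioxygenation across C-5: the C-4 carbinol and C-6 benzoate carbons are both carbonyls in the precursor, so C-10 is doubly activated and C-4 is the olefination site. The precursor is a monocyclic 2-acetylpiperitone; the diene is later reduced to the C-3=C-4 alkene, which is opened to the trans-diaxial diol.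

Key step: step 3

Remark: the decalin is numbered as a eudesmane (ring A = C-1 to C-5 plus C-10, ring B = C-5 to C-10, C-14 = methyl on C-10, C-15 = methyl on C-4, isopropyl on C-7; β = the face of C-14); commercial (−)-menthone is assumed to be the (2S,5R) isomer and is used free of isomenthone.

Step 1
Reactants: 1 (−)-menthone; 2 1-acetyl-1H-benzotriazole
Product: 4 (3R,6S)-2-acetyl-3-methyl-6-(propan-2-yl)cyclohexan-1-one, via lithium enolate 3 (not isolated)
Conditions: LiN(iPr)2 (2.1 equiv), THF, −78 °C; then 2, −78 → 0 °C; aq. HCl work-up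
Reagents that add atoms: 1-acetyl-1H-benzotriazole, CC(=O)n1nnc2ccccc12
Why: LiN(iPr)2 removes a proton from the less hindered C-6 methylene of menthone (kinetic enolate) and the lithium enolate is C-acylated by the N-acylbenzotriazole (Claisen-type acylation), which leaves the isopropyl-bearing centre untouched; the new centre between the carbonyls is enolised and is removed in step 2.

Step 2
Reactants: 4 (3R,6S)-2-acetyl-3-methyl-6-(propan-2-yl)cyclohexan-1-one
Product: 5 (6S)-2-acetyl-3-methyl-6-(propan-2-yl)cyclohex-2-en-1-one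
Conditions: DDQ (1.1 equiv), 1,4-dioxane, 25 °C
Reagents that add atoms: none
Why: Dehydrogenation with DDQ (hydride abstraction from the tertiary C-3–H of the enolised β-diketone, as in the DDQ dehydrogenation of 2-hydroxymethylene ketones) should give the alkylidene β-diketone, since C-3 carries the only hydrogen β to the diketone carbon; no stereocentre is formed and C-6 keeps its configuration.

Step 3
Reactants: 5 (6S)-2-acetyl-3-methyl-6-(propan-2-yl)cyclohex-2-en-1-one; 6 allyltriphenylphosphonium bromide
Product: 9 (2S,4aS)-4a,8-dimethyl-2-(propan-2-yl)-3,4,4a,5-tetrahydronaphthalen-1(2H)-one, via phosphonium enolate betaine 7 (not isolated), via unconjugated 1,3-dienone 8 (not isolated)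
Conditions: 6, KN(SiMe3)2 (slight deficit to 6), THF, −78 °C; add 5, −78 → 50 °C; then DBU (cat.), 25 °C; chromatography to remove the C-4a epimer
Reagents that add atoms: allyltriphenylphosphonium bromide, C=CC[P+](c1ccccc1)(c1ccccc1)c1ccccc1.[Br-]
Why: The γ-carbon of allylidenetriphenylphosphorane adds to C-10, the β-carbon of the alkylidene β-diketone (Michael addition, C-1–C-10), proton transfer from C-1 regenerates an allylic ylide, its α-carbon C-3 olefinates the acetyl carbonyl C-4 intramolecularly (Wittig, C-3=C-4) with loss of Ph3PO, and DBU then moves the diene into conjugation with the C-6 ketone. The closest known reaction type is the cyclohexadiene annulation of alkylidene acetoacetates and enones with allylidenephosphoranes; the alternative order (Wittig at C-4, then thermal disrotatory 6π-electrocyclisation of the 2-acyl triene) would form the same two bonds and the same product. Ring A is closed in the olefination step by attack of the ylide carbon on the exocyclic acetyl carbonyl (6-exo-trig, via the oxaphosphetane). The only new stereocentre, quaternary C-10, is set when C-1–C-10 forms, under the influence of the remote C-7 isopropyl group alone, so both C-10 epimers are expected and the (2S,4aS) isomer, in which the equatorial isopropyl group is cis to the methyl group, is separated. The step needs addition and olefination to outrun proton abstraction from the γ-positions of 5, and olefination at C-4 instead of C-6: the ring carbonyl is more hindered and its olefination would give a bridgehead alkene. A slight deficit of base leaves no free amide to epimerise C-7, whose proton is far less acidic than the phosphonium salt.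

Step 4
Reactants: 9 (2S,4aS)-4a,8-dimethyl-2-(propan-2-yl)-3,4,4a,5-tetrahydronaphthalen-1(2H)-one
Product: 11 (2S,4aR,8aR)-4a,8-dimethyl-2-(propan-2-yl)-3,4,4a,5,6,8a-hexahydronaphthalen-1(2H)-one, via lithium dienolate 10 (not isolated)
Conditions: Li, NH3(l)–THF, t-BuOH (1 equiv), −78 °C; then NH4Cl (solid); used crude
Reagents that add atoms: none
Why: Dissolving-metal reduction (Birch-type) of the linear dienone gives, after protonation at C-2, the conjugated lithium dienolate 10, and kinetic protonation of 10 at the α-carbon C-5 from the α face (axial, anti to the C-10 methyl) should give the β,γ-unsaturated ketone with trans ring fusion (reductive deconjugation).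

Step 5
Reactants: 11 (2S,4aR,8aR)-4a,8-dimethyl-2-(propan-2-yl)-3,4,4a,5,6,8a-hexahydronaphthalen-1(2H)-one
Product: 12 (1R,2S,4aR,8aR)-4a,8-dimethyl-2-(propan-2-yl)-1,2,3,4,4a,5,6,8a-octahydronaphthalen-1-ol
Conditions: NaBH4, CeCl3·7H2O, MeOH, −40 → 0 °C
Reagents that add atoms: none
Why: Luche reduction should deliver hydride to C-6 from the α face (equatorial attack), because the axial C-10 methyl blocks the β face as in 5α-6-oxo steroids, giving the axial 6β-alcohol without conjugating the β,γ-enone.

Step 6
Reactants: 12 (1R,2S,4aR,8aR)-4a,8-dimethyl-2-(propan-2-yl)-1,2,3,4,4a,5,6,8a-octahydronaphthalen-1-ol; 13 benzoyl chloride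
Product: 14 (1R,2S,4aR,8aR)-4a,8-dimethyl-2-(propan-2-yl)-1,2,3,4,4a,5,6,8a-octahydronaphthalen-1-yl benzoate
Conditions: BzCl, pyridine, DMAP (cat.), CH2Cl2, 25 → 40 °C
Reagents that add atoms: benzoyl chloride, O=C(Cl)c1ccccc1
Why: DMAP-catalysed acyl transfer (nucleophilic catalysis) should esterify the hindered axial secondary alcohol with benzoyl chloride without touching any stereocentre.

Step 7
Reactants: 14 (1R,2S,4aR,8aR)-4a,8-dimethyl-2-(propan-2-yl)-1,2,3,4,4a,5,6,8a-octahydronaphthalen-1-yl benzoate; 15 3-chloroperoxybenzoic acid; 16 water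
Product: 18 (1R,2S,4aS,7R,8R,8aS)-7,8-dihydroxy-4a,8-dimethyl-2-(propan-2-yl)decahydronaphthalen-1-yl benzoate, via α-epoxide 17 (not isolated)
Conditions: mCPBA, CH2Cl2, 0 °C; then THF–H2O, HClO4 (cat.), 25 °C
Reagents that add atoms: 3-chloroperoxybenzoic acid, O=C(OO)c1cccc(Cl)c1; water, O
Why: Prilezhaev epoxidation should take place on the α face of the C-3=C-4 alkene (the β face is shielded by the C-10 methyl and the 6β-benzoate), and acid-catalysed opening of epoxide 17 at the tertiary C-4 by water from the β face (trans-diaxial opening, Fürst–Plattner rule, possibly relayed by the neighbouring benzoate whose dioxanylium ion returns the secondary ester) should set 3α-OH and 4β-OH.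

Compound list
1 | (−)-menthone, (2S,5R)-5-methyl-2-(propan-2-yl)cyclohexan-1-one | CC(C)[C@@H]1CC[C@@H](C)CC1=O | starting material
2 | 1-acetyl-1H-benzotriazole | CC(=O)n1nnc2ccccc12 | starting material
3 | lithium (3R,6S)-3-methyl-6-(propan-2-yl)cyclohex-1-en-1-olate (kinetic enolate of 1) | CC(C)[C@@H]1CC[C@@H](C)C=C1[O-].[Li+] | intermediate
4 | (3R,6S)-2-acetyl-3-methyl-6-(propan-2-yl)cyclohexan-1-one (keto–enol mixture, C-2 not defined) | CC(C)[C@@H]1CC[C@@H](C)C(C(C)=O)C1=O | intermediate
5 | (6S)-2-acetyl-3-methyl-6-(propan-2-yl)cyclohex-2-en-1-one | CC(C)[C@@H]1CCC(C)=C(C(C)=O)C1=O | intermediate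
6 | allyltriphenylphosphonium bromide | C=CC[P+](c1ccccc1)(c1ccccc1)c1ccccc1.[Br-] | starting material
7 | Michael adduct betaine: (E)-3-(ring-B C-10)prop-1-enyl(triphenyl)phosphonium, β-diketone enolate form (C-10 configured as in 9) | CC(C)[C@@H]1CC[C@@](C)(C/C=C/[P+](c2ccccc2)(c2ccccc2)c2ccccc2)C(=C(C)[O-])C1=O | intermediate
8 | (2S,4aS)-4a,8-dimethyl-2-(propan-2-yl)-3,4,4a,8a-tetrahydronaphthalen-1(2H)-one (7αH-eudesma-1,3-dien-6-one, C-5 epimers) | CC(C)[C@@H]1CC[C@@]2(C)C=CC=C(C)C2C1=O | intermediate
9 | (2S,4aS)-4a,8-dimethyl-2-(propan-2-yl)-3,4,4a,5-tetrahydronaphthalen-1(2H)-one (7αH-eudesma-2,4-dien-6-one) | CC(C)[C@@H]1CC[C@@]2(C)CC=CC(C)=C2C1=O | intermediate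
10 | lithium (2S,4aR)-4a,8-dimethyl-2-(propan-2-yl)-2,3,4,4a,5,6-hexahydronaphthalen-1-olate (dienolate) | CC(C)[C@@H]1CC[C@@]2(C)CCC=C(C)C2=C1[O-].[Li+] | intermediate
11 | (2S,4aR,8aR)-4a,8-dimethyl-2-(propan-2-yl)-3,4,4a,5,6,8a-hexahydronaphthalen-1(2H)-one (5αH,7αH-eudesm-3-en-6-one) | CC(C)[C@@H]1CC[C@@]2(C)CCC=C(C)[C@@H]2C1=O | intermediate
12 | (1R,2S,4aR,8aR)-4a,8-dimethyl-2-(propan-2-yl)-1,2,3,4,4a,5,6,8a-octahydronaphthalen-1-ol (5αH,7αH-eudesm-3-en-6β-ol) | CC(C)[C@@H]1CC[C@@]2(C)CCC=C(C)[C@@H]2[C@@H]1O | intermediate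
13 | benzoyl chloride | O=C(Cl)c1ccccc1 | starting material
14 | (1R,2S,4aR,8aR)-4a,8-dimethyl-2-(propan-2-yl)-1,2,3,4,4a,5,6,8a-octahydronaphthalen-1-yl benzoate (5αH,7αH-eudesm-3-en-6β-yl benzoate) | CC(C)[C@@H]1CC[C@@]2(C)CCC=C(C)[C@@H]2[C@@H]1OC(=O)c1ccccc1 | intermediate
15 | 3-chloroperoxybenzoic acid | O=C(OO)c1cccc(Cl)c1 | starting material
16 | water | O | starting material
17 | 3α,4α-epoxy-5αH,7αH-eudesman-6β-yl benzoate | CC(C)[C@@H]1CC[C@@]2(C)CC[C@H]3O[C@@]3(C)[C@@H]2[C@@H]1OC(=O)c1ccccc1 | intermediate
18 | (1R,2S,4aS,7R,8R,8aS)-7,8-dihydroxy-4a,8-dimethyl-2-(propan-2-yl)decahydronaphthalen-1-yl benzoate (3α,4β-dihydroxy-5αH,7αH-eudesman-6β-yl benzoate) | CC(C)[C@@H]1CC[C@@]2(C)CC[C@@H](O)[C@](C)(O)[C@@H]2[C@@H]1OC(=O)c1ccccc1 | target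

Total step count: 7. Longest linear sequence: 7 steps, from (−)-menthone 1 to 18.

Steps most likely to fail

Step 3. The ylide may act as a base toward the γ-positions of 5 (C-9 and the C-10 methyl), which would consume it as the phosphonium salt and 5 as its dienolate. The remote isopropyl group may discriminate poorly between the two faces of C-10, and olefination at C-4 before the Michael addition may leave a triene of the wrong geometry uncyclised. Fallback: ring A is built in the classical order from (−)-menthone 1, with the last bond made by aldol condensation. Enolate 3 is silylated (LiN(iPr)2, Me3SiCl, THF, −78 °C) to trimethyl{[(3R,6S)-3-methyl-6-(propan-2-yl)cyclohex-1-en-1-yl]oxy}silane F1. Saegusa–Ito oxidation (Pd(OAc)2, MeCN) should give (S)-piperitone F2. Copper-catalysed conjugate addition of CH2=CH(CH2)3MgBr (CuBr·SMe2, THF, −40 °C) should give (3R,6S)-3-methyl-3-(pent-4-en-1-yl)-6-(propan-2-yl)cyclohexan-1-one F3, after removal of its C-3 epimer. Wacker oxidation (PdCl2, CuCl, O2, DMF–H2O) should give the 4-oxopentyl ketone F4. Intramolecular aldol condensation (KOH, MeOH, reflux) should close ring A to the conjugated enone (2S,4aR)-4a,8-dimethyl-2-(propan-2-yl)-3,4,4a,5,6,7-hexahydronaphthalen-1(2H)-one F5. Deconjugation (KOt-Bu, t-BuOH, then fast quench with aqueous AcOH, kinetic α-protonation) comes back to the route at 11.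

Step 4. The reduced species may be protonated at C-4 instead of C-2, the ketone may be over-reduced, or the β,γ-unsaturated ketone may slip into conjugation with C-6 during quench and isolation. Fallback: the order of reductions is changed from dienone 9. Luche reduction (NaBH4, CeCl3·7H2O, MeOH) should give (1R,2S,4aS)-4a,8-dimethyl-2-(propan-2-yl)-1,2,3,4,4a,5-hexahydronaphthalen-1-ol F6. Benzoylation (BzCl, pyridine, DMAP) should give its benzoate F7. 1,4-Hydrogenation of the homoannular cisoid diene (H2, Cr(CO)3(η6-naphthalene), THF) should add hydrogen to C-2 and C-5 from the α face and comes back to the route at 14.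

Step 2. Hydride abstraction may continue toward aromatisation of ring B, or 5 may tautomerise to its dienol under the acidic hydroquinone.

Further compounds
F1 | step 3 | trimethyl{[(3R,6S)-3-methyl-6-(propan-2-yl)cyclohex-1-en-1-yl]oxy}silane | CC(C)[C@@H]1CC[C@@H](C)C=C1O[Si](C)(C)C
F2 | step 3 | (6S)-3-methyl-6-(propan-2-yl)cyclohex-2-en-1-one ((S)-piperitone) | CC(C)[C@@H]1CCC(C)=CC1=O
F3 | step 3 | (3R,6S)-3-methyl-3-(pent-4-en-1-yl)-6-(propan-2-yl)cyclohexan-1-one | CC(C)[C@@H]1CC[C@@](C)(CCCC=C)CC1=O
F4 | step 3 | (3R,6S)-3-methyl-3-(4-oxopentyl)-6-(propan-2-yl)cyclohexan-1-one | CC(C)[C@@H]1CC[C@@](C)(CCCC(C)=O)CC1=O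
F5 | step 3 | (2S,4aR)-4a,8-dimethyl-2-(propan-2-yl)-3,4,4a,5,6,7-hexahydronaphthalen-1(2H)-one | CC(C)[C@@H]1CC[C@@]2(C)CCCC(C)=C2C1=O
F6 | step 4 | (1R,2S,4aS)-4a,8-dimethyl-2-(propan-2-yl)-1,2,3,4,4a,5-hexahydronaphthalen-1-ol | CC(C)[C@@H]1CC[C@@]2(C)CC=CC(C)=C2[C@@H]1O
F7 | step 4 | (1R,2S,4aS)-4a,8-dimethyl-2-(propan-2-yl)-1,2,3,4,4a,5-hexahydronaphthalen-1-yl benzoate | CC(C)[C@@H]1CC[C@@]2(C)CC=CC(C)=C2[C@@H]1OC(=O)c1ccccc1
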